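With C1 as the quaternary carbinol, C2 CHOBz, C3 CHOH, C4=C5 the alkene, C6 the ketone and C7 the CH2OBz carbon, everything rests on cutting C5–C6. The C6 ketone conjugated to the cis C4=C5 bond of the six-membered carbocycle is an isomer of an open chain that ends in a C6 aldehyde and a terminal C4≡C5 alkyne. One rhodium-catalysed, fully atom-economic addition of the C6–H bond across that alkyne closes the only ring and creates the enone while C1–C3 stay untouched. The precursor is hex-5-ynal 23: C1 OTES, C2 and C7 benzoates, C3 OTBS; C2/C3 come from diethyl D-tartrate, C1 from a chelate-controlled vinyl addition.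

Key step: step 14

Remark on the chemistry: the target SMILES is read as (1R,2S,3R) in the numbering above. That places C1–OH trans to C2–OBz and C2–OBz trans to C3–OH. The threo C2/C3 pair maps onto (S,S)-tartrate, and the labels C1–C7 are used for all intermediates.

Design notes:
- **Benzoates:** they enter only after the last methanolic base and the last organometallic step.
- **C7:** it is carried as CH2Cl through the Grignard step, so that the C2 PMB ether is the only good ligand for magnesium.
- **C1 silyl ether:** it is treated purely as protection.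

Step 1
Reactants: 1 diethyl D-tartrate
Product: 3 diethyl (2S,3S)-2-hydroxy-3-[(4-methoxybenzyl)oxy]butanedioate, via stannylene acetal 2 (not isolated)
Conditions: Bu2SnO, toluene, reflux (–H2O); then PMBCl, CsF, DMF, rt
Reagents that add atoms: 4-methoxybenzyl chloride, COc1ccc(CCl)cc1; dibutyltin oxide, CCCC[Sn](=O)CCCC (its tin stays only in 2)
Why: Stannylene-acetal-mediated mono-O-alkylation: the tin acetal activates one oxygen only, and since 1 is C2-symmetric either oxygen gives the same ether, so C2–O (PMB) and C3–O (free) are told apart without a selectivity problem and without touching a stereocentre.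

Step 2
Reactants: 3 diethyl (2S,3S)-2-hydroxy-3-[(4-methoxybenzyl)oxy]butanedioate
Product: 5 (3S,4R)-4-hydroxy-3-[(4-methoxybenzyl)oxy]oxolan-2-one, via diol ester 4 (not isolated)
Conditions: BH3·SMe2, NaBH4 (5 mol %), THF, 0 °C to rt; MeOH; then CSA (5 mol %), CH2Cl2, rt
Reagents that add atoms: none
Why: Hydroxyl-directed borane reduction: the free C3–OH binds boron and delivers hydride only to the neighbouring C4 ester, and acid-catalysed lactonisation of the new C4–OH onto the C1 ester then masks both chain ends in a trans γ-lactone and leaves C3–OH as the only free hydroxyl.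

Step 3
Reactants: 5 (3S,4R)-4-hydroxy-3-[(4-methoxybenzyl)oxy]oxolan-2-one
Product: 6 (3S,4R)-4-[(tert-butyldimethylsilyl)oxy]-3-[(4-methoxybenzyl)oxy]oxolan-2-one
Conditions: TBSCl, imidazole, DMF, rt
Reagents that add atoms: tert-butyldimethylsilyl chloride, CC(C)(C)[Si](C)(C)Cl
Why: Imidazole-promoted silylation of the only free hydroxyl, with a base too mild to provoke β-elimination in the lactone.

Step 4
Reactants: 6 (3S,4R)-4-[(tert-butyldimethylsilyl)oxy]-3-[(4-methoxybenzyl)oxy]oxolan-2-one
Product: 7 (2S,3R)-3-[(tert-butyldimethylsilyl)oxy]-4-hydroxy-N-methoxy-2-[(4-methoxybenzyl)oxy]-N-methylbutanamide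
Conditions: MeNH(OMe)·HCl, AlMe3, CH2Cl2, 0 °C to rt
Reagents that add atoms: N,O-dimethylhydroxylamine hydrochloride, CNOC.Cl
Why: Weinreb aminolysis of a lactone with an aluminium amide frees C4–OH and turns C1 into a mono-acylating group in one operation, and the aluminium alkoxide formed is too weakly nucleophilic to start a C3-to-C4 silyl migration.

Step 5
Reactants: 7 (2S,3R)-3-[(tert-butyldimethylsilyl)oxy]-4-hydroxy-N-methoxy-2-[(4-methoxybenzyl)oxy]-N-methylbutanamide
Product: 8 (2S,3S)-3-[(tert-butyldimethylsilyl)oxy]-N-methoxy-2-[(4-methoxybenzyl)oxy]-N-methyl-4-oxobutanamide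
Conditions: Dess–Martin periodinane, CH2Cl2, 0 °C to rt (crude 7 used at once)
Reagents that add atoms: none
Why: Dess–Martin oxidation works under non-basic conditions that should not epimerise C3, and immediate use of 7 forestalls relactonisation.

Step 6
Reactants: 8 (2S,3S)-3-[(tert-butyldimethylsilyl)oxy]-N-methoxy-2-[(4-methoxybenzyl)oxy]-N-methyl-4-oxobutanamide; 9 dimethyl (1-diazo-2-oxopropyl)phosphonate
Product: 10 (2S,3R)-3-[(tert-butyldimethylsilyl)oxy]-N-methoxy-2-[(4-methoxybenzyl)oxy]-N-methylpent-4-ynamide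
Conditions: 9, K2CO3, MeOH, 0 °C to rt
Reagents that add atoms: dimethyl (1-diazo-2-oxopropyl)phosphonate 9, COP(=O)(OC)C(=[N+]=[N-])C(C)=O
Why: Ohira–Bestmann variant of the Seyferth–Gilbert homologation: the diazophosphonate anion made in situ adds to the aldehyde, and loss of phosphate and N2 with a 1,2-H shift gives the terminal alkyne (C5 from 9), while the short cold contact with carbonate should spare C3 and the Weinreb amide is inert.

Step 7
Reactants: 10 (2S,3R)-3-[(tert-butyldimethylsilyl)oxy]-N-methoxy-2-[(4-methoxybenzyl)oxy]-N-methylpent-4-ynamide; 11 chloroiodomethane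
Product: 12 (3S,4R)-4-[(tert-butyldimethylsilyl)oxy]-1-chloro-3-[(4-methoxybenzyl)oxy]hex-5-yn-2-one
Conditions: 11 (3.5 equiv), MeLi·LiBr (3.3 equiv), THF–Et2O, –78 °C
Reagents that add atoms: chloroiodomethane 11, ClCI
Why: Acylation of a lithium carbenoid by a Weinreb amide: chloromethyllithium generated in the presence of 10 adds only once because the chelated tetrahedral adduct survives until the quench, and one extra equivalent is consumed by the alkyne C–H.

Step 8
Reactants: 12 (3S,4R)-4-[(tert-butyldimethylsilyl)oxy]-1-chloro-3-[(4-methoxybenzyl)oxy]hex-5-yn-2-one; 13 vinylmagnesium bromide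
Product: 14 (3S,4S,5R)-5-[(tert-butyldimethylsilyl)oxy]-3-(chloromethyl)-4-[(4-methoxybenzyl)oxy]hept-1-en-6-yn-3-ol
Conditions: 13 (3 equiv), THF, –78 °C, cold quench
Reagents that add atoms: vinylmagnesium bromide 13, C=C[Mg]Br
Why: Cram-chelate-controlled Grignard addition: magnesium locks the C1 carbonyl oxygen and the C2 PMB ether oxygen in a five-membered chelate (the C7 chloride and the C3 silyl ether are poor ligands), so vinyl (C6) attacks the face that carries C2–H, anti to the C3 branch, which sets C1–O and C2–O threo along C6–C1–C2–C3, that is trans in the later ring.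

Step 9
Reactants: 14 (3S,4S,5R)-5-[(tert-butyldimethylsilyl)oxy]-3-(chloromethyl)-4-[(4-methoxybenzyl)oxy]hept-1-en-6-yn-3-ol; 15 benzoic acid
Product: 17 (2R,3S,4R)-4-[(tert-butyldimethylsilyl)oxy]-2-ethenyl-2-hydroxy-3-[(4-methoxybenzyl)oxy]hex-5-yn-1-yl benzoate, via vinyl epoxide 16 (not isolated)
Conditions: K2CO3, MeOH, 0 °C to rt; filter, evaporate; 15 (2 equiv), Cs2CO3 (10 mol %), DMF, 70 °C
Reagents that add atoms: benzoic acid 15, O=C(O)c1ccccc1
Why: Base-induced ring closure of the halohydrin followed by SN2 opening of the 2,2-disubstituted epoxide by benzoate at the unhindered C7 methylene in a benzoic acid buffer; the C1–O bond is never broken, so C1 keeps its configuration.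

Step 10
Reactants: 17 (2R,3S,4R)-4-[(tert-butyldimethylsilyl)oxy]-2-ethenyl-2-hydroxy-3-[(4-methoxybenzyl)oxy]hex-5-yn-1-yl benzoate
Product: 18 (2R,3S,4R)-4-[(tert-butyldimethylsilyl)oxy]-2-ethenyl-2,3-dihydroxyhex-5-yn-1-yl benzoate
Conditions: DDQ, CH2Cl2–pH 7 buffer (10:1), 0 °C to rt
Reagents that add atoms: none
Why: Oxidative PMB cleavage with DDQ (hydride abstraction, then hydrolysis), in which the water present should intercept the oxocarbenium ion before C1–OH does, while silyl ether, benzoate, alkene and alkyne are inert.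

Step 11
Reactants: 18 (2R,3S,4R)-4-[(tert-butyldimethylsilyl)oxy]-2-ethenyl-2,3-dihydroxyhex-5-yn-1-yl benzoate; 19 benzoyl chloride
Product: 20 (2R,3S,4R)-3-(benzoyloxy)-4-[(tert-butyldimethylsilyl)oxy]-2-ethenyl-2-hydroxyhex-5-yn-1-yl benzoate
Conditions: 19, pyridine, DMAP (cat.), CH2Cl2, 0 °C to rt
Reagents that add atoms: benzoyl chloride 19, O=C(Cl)c1ccccc1
Why: DMAP-catalysed acylation takes the secondary C2–OH and leaves the tertiary C1–OH alone, and acylating before C1 is silylated keeps the crowded C2–OH accessible.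

Step 12
Reactants: 20 (2R,3S,4R)-3-(benzoyloxy)-4-[(tert-butyldimethylsilyl)oxy]-2-ethenyl-2-hydroxyhex-5-yn-1-yl benzoate
Product: 21 (2R,3S,4R)-3-(benzoyloxy)-4-[(tert-butyldimethylsilyl)oxy]-2-ethenyl-2-[(triethylsilyl)oxy]hex-5-yn-1-yl benzoate
Conditions: TESOTf, 2,6-lutidine, CH2Cl2, –78 to 0 °C
Reagents that add atoms: triethylsilyl trifluoromethanesulfonate, CC[Si](CC)(CC)OS(=O)(=O)C(F)(F)F
Why: Silylation of a hindered tertiary alcohol with a silyl triflate and a non-nucleophilic base; the ether blocks hemiacetal formation and α-ketol shift in the coming α-oxygenated aldehyde.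

Step 13
Reactants: 21 (2R,3S,4R)-3-(benzoyloxy)-4-[(tert-butyldimethylsilyl)oxy]-2-ethenyl-2-[(triethylsilyl)oxy]hex-5-yn-1-yl benzoate
Product: 23 (2R,3S,4R)-3-(benzoyloxy)-4-[(tert-butyldimethylsilyl)oxy]-2-formyl-2-[(triethylsilyl)oxy]hex-5-yn-1-yl benzoate, via secondary ozonide 22 (not isolated)
Conditions: O3, CH2Cl2, –78 °C, Sudan III end point; PPh3, –78 °C to rt
Reagents that add atoms: ozone, [O-][O+]=O
Why: Ozonolysis with reductive work-up: ozone attacks a monosubstituted alkene far faster than a terminal alkyne and the dye marks the end point, so only the vinyl group is cleaved to the C6 aldehyde, which cannot epimerise because C1 bears no hydrogen.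

Step 14
Reactants: 23 (2R,3S,4R)-3-(benzoyloxy)-4-[(tert-butyldimethylsilyl)oxy]-2-formyl-2-[(triethylsilyl)oxy]hex-5-yn-1-yl benzoate
Product: 24 {(1R,5R,6S)-6-(benzoyloxy)-5-[(tert-butyldimethylsilyl)oxy]-2-oxo-1-[(triethylsilyl)oxy]cyclohex-3-en-1-yl}methyl benzoate
Conditions: [Rh(nbd)2]BF4/dppe (10 mol %, H2-activated), degassed acetone, 0.01 M, 60–90 °C
Reagents that add atoms: none
Why: Proposed new method: cationic Rh(I)–dppe, held by the tethered C4≡C5 π bond, inserts into the C6–H bond to give an acyl rhodium(III) hydride; hydride moves to C4 and rhodium to C5, the first-formed alkenyl rhodium (Rh trans to C3) cannot sit in a seven-membered rhodacycle and turns over through an η2-vinyl/carbenoid form, and C5–C6 reductive elimination releases the cis-enone. The closest known reaction types are the Rh(I)/bisphosphine trans-hydroacylation of 4-alkynals to cyclopentenones, the cyclisation of 5- and 6-alkynals with related catalysts and the linear-selective intermolecular hydroacylation of terminal alkynes, but an endo closure to a six-membered enone from a terminal, fully oxygenated 5-alkynal has not been shown. The single ring is closed in the 6-endo-dig mode. No stereocentre is created, and C1–C3 are safe because C1 bears no hydrogen and the medium is neutral. The step needs endo over 5-exo closure and alkyne insertion over decarbonylation: C5 is unsubstituted whereas C4 is shielded by the C3 OTBS group, which steers rhodium to C5, and the quaternary C1 together with the 1,3-related bulky silyl ethers on C1 and C3 disfavours the extended chain and folds C6 towards C5. An oxygen on C1 could reach the acyl metal only through a four-membered ring, so the alkyne itself is relied on as the anchoring ligand, and high dilution in weakly coordinating acetone is used against alkyne oligomerisation.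

Step 15
Reactants: 24 {(1R,5R,6S)-6-(benzoyloxy)-5-[(tert-butyldimethylsilyl)oxy]-2-oxo-1-[(triethylsilyl)oxy]cyclohex-3-en-1-yl}methyl benzoate
Product: 25 [(1R,5R,6S)-6-(benzoyloxy)-1,5-dihydroxy-2-oxocyclohex-3-en-1-yl]methyl benzoate
Conditions: HF·pyridine, pyridine, THF, 0 °C to rt
Reagents that add atoms: none
Why: Fluoride-mediated desilylation in an acidic medium removes both silyl ethers in one operation, and since no alkoxide is ever present, benzoyl migration from C2–O to C1–O or C3–O and base-induced elimination in the γ-hydroxy enone should be avoided.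

Compound list
1 | diethyl D-tartrate, diethyl (2S,3S)-2,3-dihydroxybutanedioate | CCOC(=O)[C@@H](O)[C@H](O)C(=O)OCC | starting material
2 | diethyl (4S,5S)-2,2-dibutyl-1,3,2-dioxastannolane-4,5-dicarboxylate | CCOC(=O)[C@@H]1[C@H](O[Sn](CCCC)(CCCC)O1)C(=O)OCC | intermediate
3 | diethyl (2S,3S)-2-hydroxy-3-[(4-methoxybenzyl)oxy]butanedioate | CCOC(=O)[C@@H](OCc1ccc(OC)cc1)[C@H](O)C(=O)OCC | intermediate
4 | ethyl (2S,3R)-3,4-dihydroxy-2-[(4-methoxybenzyl)oxy]butanoate | CCOC(=O)[C@@H](OCc1ccc(OC)cc1)[C@H](O)CO | intermediate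
5 | (3S,4R)-4-hydroxy-3-[(4-methoxybenzyl)oxy]oxolan-2-one | O=C1[C@@H](OCc2ccc(OC)cc2)[C@H](O)CO1 | intermediate
6 | (3S,4R)-4-[(tert-butyldimethylsilyl)oxy]-3-[(4-methoxybenzyl)oxy]oxolan-2-one | O=C1[C@@H](OCc2ccc(OC)cc2)[C@H](O[Si](C)(C)C(C)(C)C)CO1 | intermediate
7 | (2S,3R)-3-[(tert-butyldimethylsilyl)oxy]-4-hydroxy-N-methoxy-2-[(4-methoxybenzyl)oxy]-N-methylbutanamide | CON(C)C(=O)[C@@H](OCc1ccc(OC)cc1)[C@H](O[Si](C)(C)C(C)(C)C)CO | intermediate
8 | (2S,3S)-3-[(tert-butyldimethylsilyl)oxy]-N-methoxy-2-[(4-methoxybenzyl)oxy]-N-methyl-4-oxobutanamide | CON(C)C(=O)[C@@H](OCc1ccc(OC)cc1)[C@H](O[Si](C)(C)C(C)(C)C)C=O | intermediate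
9 | dimethyl (1-diazo-2-oxopropyl)phosphonate | COP(=O)(OC)C(=[N+]=[N-])C(C)=O | starting material
10 | (2S,3R)-3-[(tert-butyldimethylsilyl)oxy]-N-methoxy-2-[(4-methoxybenzyl)oxy]-N-methylpent-4-ynamide | CON(C)C(=O)[C@@H](OCc1ccc(OC)cc1)[C@H](O[Si](C)(C)C(C)(C)C)C#C | intermediate
11 | chloroiodomethane | ClCI | starting material
12 | (3S,4R)-4-[(tert-butyldimethylsilyl)oxy]-1-chloro-3-[(4-methoxybenzyl)oxy]hex-5-yn-2-one | ClCC(=O)[C@@H](OCc1ccc(OC)cc1)[C@H](O[Si](C)(C)C(C)(C)C)C#C | intermediate
13 | vinylmagnesium bromide | C=C[Mg]Br | starting material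
14 | (3S,4S,5R)-5-[(tert-butyldimethylsilyl)oxy]-3-(chloromethyl)-4-[(4-methoxybenzyl)oxy]hept-1-en-6-yn-3-ol | C=C[C@@](O)(CCl)[C@@H](OCc1ccc(OC)cc1)[C@H](O[Si](C)(C)C(C)(C)C)C#C | intermediate
15 | benzoic acid | O=C(O)c1ccccc1 | starting material
16 | (2R)-2-{(1S,2R)-2-[(tert-butyldimethylsilyl)oxy]-1-[(4-methoxybenzyl)oxy]but-3-yn-1-yl}-2-ethenyloxirane | C=C[C@@]1(CO1)[C@@H](OCc2ccc(OC)cc2)[C@H](O[Si](C)(C)C(C)(C)C)C#C | intermediate
17 | (2R,3S,4R)-4-[(tert-butyldimethylsilyl)oxy]-2-ethenyl-2-hydroxy-3-[(4-methoxybenzyl)oxy]hex-5-yn-1-yl benzoate | C=C[C@@](O)(COC(=O)c1ccccc1)[C@@H](OCc1ccc(OC)cc1)[C@H](O[Si](C)(C)C(C)(C)C)C#C | intermediate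
18 | (2R,3S,4R)-4-[(tert-butyldimethylsilyl)oxy]-2-ethenyl-2,3-dihydroxyhex-5-yn-1-yl benzoate | C=C[C@@](O)(COC(=O)c1ccccc1)[C@@H](O)[C@H](O[Si](C)(C)C(C)(C)C)C#C | intermediate
19 | benzoyl chloride | O=C(Cl)c1ccccc1 | starting material
20 | (2R,3S,4R)-3-(benzoyloxy)-4-[(tert-butyldimethylsilyl)oxy]-2-ethenyl-2-hydroxyhex-5-yn-1-yl benzoate | C=C[C@@](O)(COC(=O)c1ccccc1)[C@@H](OC(=O)c1ccccc1)[C@H](O[Si](C)(C)C(C)(C)C)C#C | intermediate
21 | (2R,3S,4R)-3-(benzoyloxy)-4-[(tert-butyldimethylsilyl)oxy]-2-ethenyl-2-[(triethylsilyl)oxy]hex-5-yn-1-yl benzoate | C=C[C@@](O[Si](CC)(CC)CC)(COC(=O)c1ccccc1)[C@@H](OC(=O)c1ccccc1)[C@H](O[Si](C)(C)C(C)(C)C)C#C | intermediate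
22 | secondary ozonide of 21 (1,2,4-trioxolan-3-yl on C1 in place of vinyl, C1–C3 as in 21, ozonide carbon undefined) | O1OCOC1[C@@](O[Si](CC)(CC)CC)(COC(=O)c2ccccc2)[C@@H](OC(=O)c2ccccc2)[C@H](O[Si](C)(C)C(C)(C)C)C#C | intermediate
23 | (2R,3S,4R)-3-(benzoyloxy)-4-[(tert-butyldimethylsilyl)oxy]-2-formyl-2-[(triethylsilyl)oxy]hex-5-yn-1-yl benzoate | O=C[C@@](O[Si](CC)(CC)CC)(COC(=O)c1ccccc1)[C@@H](OC(=O)c1ccccc1)[C@H](O[Si](C)(C)C(C)(C)C)C#C | intermediate
24 | {(1R,5R,6S)-6-(benzoyloxy)-5-[(tert-butyldimethylsilyl)oxy]-2-oxo-1-[(triethylsilyl)oxy]cyclohex-3-en-1-yl}methyl benzoate | O=C(OC[C@]1(O[Si](CC)(CC)CC)C(=O)C=C[C@@H](O[Si](C)(C)C(C)(C)C)[C@@H]1OC(=O)c1ccccc1)c1ccccc1 | intermediate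
25 | [(1R,5R,6S)-6-(benzoyloxy)-1,5-dihydroxy-2-oxocyclohex-3-en-1-yl]methyl benzoate | O=C(OC[C@]1(O)C(=O)C=C[C@@H](O)[C@@H]1OC(=O)c1ccccc1)c1ccccc1 | target

Total step count: 15. Longest linear sequence: 15 steps, from 1 to 25.

Steps most likely to fail

1. **Step 14.** The closure may run in the exo sense. The acyl rhodium hydride may lose CO before the alkyne inserts, or the terminal alkyne may oligomerise. The fallback uses known chemistry, sets out from 23 and returns at 24.
   - Lindlar semi-hydrogenation of the alkyne gives the alkenal F1.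
   - Nozaki–Hiyama–Kishi addition of vinyl bromide (CrCl2, cat. NiCl2, DMF) tolerates the benzoates and gives the dienol F2, a C6 epimer mixture of no consequence.
   - Ring-closing metathesis with a second-generation Grubbs catalyst forms C4=C5 and gives the cyclohexenol F3.
   - Dess–Martin oxidation of C6–OH then delivers 24. In this variant C5 comes from vinyl bromide.

2. **Step 8.** Facial selectivity may erode if an open transition state competes with the magnesium chelate, and enolisation of the chloroketone may epimerise C2. The fallback reverses the order in which C6 and C7 are attached. It sets out from 10 and returns at 16.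
   - Reagent 13 converts the Weinreb amide into the vinyl ketone F4.
   - Dimethylsulfonium methylide (Me3SI, KHMDS, THF, low temperature; Corey–Chaykovsky epoxidation) cannot be chelated, so it adds C7 in 1,2 fashion under polar Felkin–Anh control.
   - The opposite face is attacked, but by the other carbon, so the same C1 configuration should result.
   - Epoxide 16 enters the second half of step 9.

3. **Step 9.** The vinyl epoxide may open at the tertiary allylic carbon or in the SN2′ sense, or the silyl group may migrate from C3–O to the C1 alkoxide. The fallback avoids the epoxide. It sets out from 12 and returns at 17.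
   - Caesium benzoate (from 15 and Cs2CO3, DMF, rt) displaces the carbonyl-activated chloride and gives the α-benzoyloxy ketone F5.
   - The acyloxy oxygen of F5 is as poor a ligand for magnesium as chloride.
   - Addition of 1.2 equivalents of 13 at –78 °C, where the chelate-activated ketone reacts much faster than a benzoate, should give 17 directly.

Further compounds
F1 | step 14 | alkenal: 23 with C4≡C5 reduced to a terminal C4=CH2 alkene, C1–C3 unchanged | O=C[C@@](O[Si](CC)(CC)CC)(COC(=O)c1ccccc1)[C@@H](OC(=O)c1ccccc1)[C@H](O[Si](C)(C)C(C)(C)C)C=C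
F2 | step 14 | dienol: F1 with vinyl added to C6 (allylic alcohol, C6 epimers), C1–C3 unchanged | C=CC(O)[C@@](O[Si](CC)(CC)CC)(COC(=O)c1ccccc1)[C@@H](OC(=O)c1ccccc1)[C@H](O[Si](C)(C)C(C)(C)C)C=C
F3 | step 14 | cyclohexenol: 24 with C6 as CHOH (C6 epimers) | O=C(OC[C@]1(O[Si](CC)(CC)CC)C(O)C=C[C@@H](O[Si](C)(C)C(C)(C)C)[C@@H]1OC(=O)c1ccccc1)c1ccccc1
F4 | step 8 | (4S,5R)-5-[(tert-butyldimethylsilyl)oxy]-4-[(4-methoxybenzyl)oxy]hept-1-en-6-yn-3-one | C=CC(=O)[C@@H](OCc1ccc(OC)cc1)[C@H](O[Si](C)(C)C(C)(C)C)C#C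
F5 | step 9 | (3S,4R)-4-[(tert-butyldimethylsilyl)oxy]-3-[(4-methoxybenzyl)oxy]-2-oxohex-5-yn-1-yl benzoate | O=C(OCC(=O)[C@@H](OCc1ccc(OC)cc1)[C@H](O[Si](C)(C)C(C)(C)C)C#C)c1ccccc1
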